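C1 is the CH2OH carbon and C16 the ArCH2 carbon; ring A is the hydroquinone ring. The target needs one stereocentre (12R) and four trisubstituted olefins: 2Z (CH2OH cis to C4), 6E, 10E and 14E.
Enabling feature: carbinol carbon C12 is bonded directly to olefinic C11 and, through the single methylene C13, to olefinic C14 (alkenyl–CH(O)–CH2–alkenyl). C12–C13 can therefore start as a plain vinyl group held on boron next to C11.
Key disconnection: C11–C12 forms by a palladium-induced, enantioselective 1,2-metallate shift inside a bis(alkenyl)borate. The same catalytic turnover closes C13–C14, and C12–B becomes C12–OH in the same pot. The pieces are a C1–C11 alkenylboronate, vinyllithium and a C14–C16/ring A alkenyl bromide.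
C1–C11 piece: Johnson–Claisen (6E), β-oxido-ylide Wittig hydroxymethylation (2Z), methylalumination/borylation (10E). C14–C16/ring A piece: monobromination of one of the two equivalent methyl groups of 2,6-dimethylhydroquinone, propynylation, hydrozirconation/bromination (14E).
No ring is formed in the route (ring A is bought), and the end game is one global desilylation.

Key step: step 12

Assumption: the (Sp,Sp) antipode of the ligand is taken to give 12R, by analogy with the carbinols it gives when aryl or alkenyl groups migrate; since the sense of induction rests on the ligand alone, its mirror image would be the one to use should the analogy fail.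

Step 1
Reactants: 1 (4-bromobut-1-yn-1-yl)trimethylsilane; 2 methacrolein
Product: 4 rac-2-methyl-7-(trimethylsilyl)hept-1-en-6-yn-3-ol, via silylbutynyl Grignard reagent 3 (not isolated)
Conditions: Mg, THF, rt to 40 °C; then 2, −78 to 0 °C; aqueous work-up
Reagents that add atoms: none
Why: Grignard 1,2-addition to the enal carbonyl is fast at low temperature and the silyl cap keeps the alkyne non-acidic; the carbinol centre may be racemic because step 2 destroys it.

Step 2
Reactants: 4 rac-2-methyl-7-(trimethylsilyl)hept-1-en-6-yn-3-ol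
Product: 6 ethyl (E)-4-methyl-9-(trimethylsilyl)non-4-en-8-ynoate, via mixed ketene acetal 5 (not isolated)
Conditions: MeC(OEt)3 (excess), EtCO2H (cat.), 140 °C, EtOH distilled off
Reagents that add atoms: triethyl orthoacetate CC(OCC)(OCC)OCC
Why: Johnson–Claisen [3,3]-rearrangement through a chair transition state with the carbinol side chain equatorial (an axial chain would clash with the ethoxy group) should give the E trisubstituted olefin that becomes C6=C7.

Step 3
Reactants: 6 ethyl (E)-4-methyl-9-(trimethylsilyl)non-4-en-8-ynoate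
Product: 7 (E)-4-methyl-9-(trimethylsilyl)non-4-en-8-ynal
Conditions: i-Bu2AlH (1.05 equiv), CH2Cl2, −78 °C; aqueous work-up
Reagents that add atoms: none
Why: the tetrahedral aluminium hemiacetal formed at −78 °C survives until the quench, so this standard partial ester reduction stops at the aldehyde and leaves olefin and silylalkyne untouched.

Step 4
Reactants: 7 (E)-4-methyl-9-(trimethylsilyl)non-4-en-8-ynal
Product: 9 (2Z,6E)-2,6-dimethyl-11-(trimethylsilyl)undeca-2,6-dien-10-yn-1-ol, via lithium β-oxido ylide 8 (not isolated)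
Conditions: EtPPh3Br, n-BuLi, THF, 0 °C; 7, −78 °C; n-BuLi (second equiv), −78 to 0 °C; dry (CH2O)n, 0 °C to rt
Reagents that add atoms: ethyltriphenylphosphonium bromide CC[P+](c1ccccc1)(c1ccccc1)c1ccccc1.[Br-]; formaldehyde (from paraformaldehyde) C=O
Why: Wittig reaction in its β-oxido-ylide (Wittig–Schlosser, SCOOPY) form: the lithium betaine from 7 and the ethylidene ylide is deprotonated to 8, which adds formaldehyde at carbon, and syn-loss of Ph3PO through the older oxido group should place the new CH2OH cis to the chain, the established outcome for 2-methylalk-2-en-1-ols made this way (2Z).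

Step 5
Reactants: 9 (2Z,6E)-2,6-dimethyl-11-(trimethylsilyl)undeca-2,6-dien-10-yn-1-ol
Product: 10 tert-butyl{[(2Z,6E)-2,6-dimethyl-11-(trimethylsilyl)undeca-2,6-dien-10-yn-1-yl]oxy}dimethylsilane
Conditions: TBSCl, imidazole, CH2Cl2, 0 °C to rt
Reagents that add atoms: tert-butyldimethylsilyl chloride CC(C)(C)[Si](C)(C)Cl
Why: standard imidazole-promoted silylation of a primary allylic alcohol, neutral enough to leave the Z olefin unchanged.

Step 6
Reactants: 10 tert-butyl{[(2Z,6E)-2,6-dimethyl-11-(trimethylsilyl)undeca-2,6-dien-10-yn-1-yl]oxy}dimethylsilane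
Product: 11 tert-butyl{[(2Z,6E)-2,6-dimethylundeca-2,6-dien-10-yn-1-yl]oxy}dimethylsilane
Conditions: K2CO3 (0.2 equiv), MeOH, rt
Reagents that add atoms: none
Why: methoxide-catalysed protiodesilylation cleaves only the C(sp)–SiMe3 bond, because an acetylide leaves silicon easily, while the hindered alkyl O–TBS ether is stable to K2CO3/MeOH.

Step 7
Reactants: 11 tert-butyl{[(2Z,6E)-2,6-dimethylundeca-2,6-dien-10-yn-1-yl]oxy}dimethylsilane
Product: 13 2-[(1E,5E,9Z)-11-(tert-butyldimethylsilyloxy)-2,6,10-trimethylundeca-1,5,9-trien-1-yl]-4,4,5,5-tetramethyl-1,3,2-dioxaborolane, via alkenyldimethylalane 12 (not isolated)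
Conditions: Me3Al (2.5 equiv), Cp2ZrCl2 (0.25 equiv), CH2Cl2, 0 °C to rt; then i-PrOBpin, 0 °C to rt
Reagents that add atoms: trimethylaluminium C[Al](C)C; 2-isopropoxy-4,4,5,5-tetramethyl-1,3,2-dioxaborolane CC(C)OB1OC(C)(C)C(C)(C)O1
Why: Negishi zirconium-catalysed methylalumination adds CH3 and Al syn across the terminal alkyne with Al on the terminal carbon (this sets 10E), and aluminium-to-boron transmetalation with the alkoxyborolane keeps that geometry, while the isolated trisubstituted olefins and the silyl ether stay inert.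

Step 8
Reactants: 14 2,6-dimethylbenzene-1,4-diol (2,6-dimethylhydroquinone)
Product: 15 2,5-bis(tert-butyldimethylsilyloxy)-1,3-dimethylbenzene
Conditions: TBSCl (2.5 equiv), imidazole, DMF, 45 °C
Reagents that add atoms: tert-butyldimethylsilyl chloride CC(C)(C)[Si](C)(C)Cl
Why: standard phenol silylation, with mild heating to bring the hindered OH between the two methyl groups to full conversion.

Step 9
Reactants: 15 2,5-bis(tert-butyldimethylsilyloxy)-1,3-dimethylbenzene
Product: 16 1-(bromomethyl)-2,5-bis(tert-butyldimethylsilyloxy)-3-methylbenzene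
Conditions: NBS (1.0 equiv), AIBN (5 mol %), PhCF3, reflux, visible light
Reagents that add atoms: N-bromosuccinimide O=C1CCC(=O)N1Br
Why: Wohl–Ziegler radical bromination in a non-polar solvent takes a benzylic hydrogen; the two methyl groups are equivalent by symmetry, so only one monobromide is possible, and the bulky silyl ethers slow electrophilic attack on ring A.

Step 10
Reactants: 16 1-(bromomethyl)-2,5-bis(tert-butyldimethylsilyloxy)-3-methylbenzene; 17 prop-1-yn-1-ylmagnesium bromide
Product: 18 1-(but-2-yn-1-yl)-2,5-bis(tert-butyldimethylsilyloxy)-3-methylbenzene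
Conditions: CuBr·SMe2 (10 mol %), THF, 0 to 50 °C
Reagents that add atoms: none
Why: copper-catalysed SN2-type coupling of an alkynyl Grignard reagent with a benzylic bromide is well precedented and tolerates aryl silyl ethers.

Step 11
Reactants: 18 1-(but-2-yn-1-yl)-2,5-bis(tert-butyldimethylsilyloxy)-3-methylbenzene
Product: 20 1-[(E)-3-bromobut-2-en-1-yl]-2,5-bis(tert-butyldimethylsilyloxy)-3-methylbenzene, via alkenylzirconocene chloride 19 (not isolated)
Conditions: Cp2Zr(H)Cl (1.8 equiv), THF, 50 °C; then NBS, 0 °C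
Reagents that add atoms: N-bromosuccinimide O=C1CCC(=O)N1Br
Why: syn-hydrozirconation followed by stereoretentive bromodezirconation; excess Cp2Zr(H)Cl and warming equilibrate the regioisomeric alkenylzirconocenes towards the one with Zr on the methyl-bearing carbon, away from the bulky benzyl group, which places Br trans to CH2Ar (E).

Step 12
Reactants: 13 2-[(1E,5E,9Z)-11-(tert-butyldimethylsilyloxy)-2,6,10-trimethylundeca-1,5,9-trien-1-yl]-4,4,5,5-tetramethyl-1,3,2-dioxaborolane; 20 1-[(E)-3-bromobut-2-en-1-yl]-2,5-bis(tert-butyldimethylsilyloxy)-3-methylbenzene; 21 tetravinylstannane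
Product: 25 (2Z,6E,10E,12R,14E)-16-[2,5-bis(tert-butyldimethylsilyloxy)-3-methylphenyl]-1-(tert-butyldimethylsilyloxy)-2,6,10,14-tetramethylhexadeca-2,6,10,14-tetraen-12-ol, via vinyllithium 22 (not isolated), via lithium bis(alkenyl)borate 23 (not isolated), via (12R)-allylboronate 24 (not isolated)
Conditions: 21, n-BuLi, pentane, 0 °C (vinyllithium settles, is washed and taken up in Et2O); 13, Et2O, 0 °C to rt, then evaporate; Pd(OAc)2 (3 mol %), (Sp,Sp)-MandyPhos [1,1'-bis{bis(4-methoxy-3,5-dimethylphenyl)phosphino}-2,2'-bis{(R)-(dimethylamino)(phenyl)methyl}ferrocene, 3.6 mol %], KOSO2CF3 (2 equiv), 20, THF, 60 °C; then pH 7 phosphate buffer, 30 % H2O2, 0 °C to rt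
Reagents that add atoms: hydrogen peroxide OO
Why: Vinyllithium adds to the empty boron orbital of 13 to give the non-symmetric bis(alkenyl)borate 23; oxidative addition of 20 to zerovalent palladium and removal of bromide as insoluble KBr give a cationic alkenylpalladium that binds the unsubstituted vinyl group, which triggers an anti-periplanar 1,2-metallate shift of alkenyl carbon C11 from boron to C12 (the C11–C12 bond), and reductive elimination then closes C13–C14. The closest known reaction type is the enantioselective palladium-catalysed conjunctive cross-coupling of bis(alkenyl)borates, together with its triflate-salt variant for C(sp2) halides. No ring is closed. C12 is the only new stereocentre: the C2-symmetric diphosphine selects the vinyl face that palladium binds, the migration is stereospecific (anti to Pd), and reductive elimination and the C–B to C–O oxidation both go with retention, so 24 and 25 should both be 12R. The step needs chemoselectivity between the two alkenyl groups on boron and against direct Suzuki-type transfer; the substrate secures it because palladium binds the sterically free CH2=CH group far better than the trisubstituted C10=C11 unit, which is therefore the migrating group, and because no base is present to promote transmetalation. Both alkenyl partners keep their geometry (retention at migrating C11, and at C14 through oxidative addition and reductive elimination), and the pH 7 oxidation spares the aryl silyl ethers.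

Step 13
Reactants: 25 (2Z,6E,10E,12R,14E)-16-[2,5-bis(tert-butyldimethylsilyloxy)-3-methylphenyl]-1-(tert-butyldimethylsilyloxy)-2,6,10,14-tetramethylhexadeca-2,6,10,14-tetraen-12-ol
Product: 26 (2Z,6E,10E,12R,14E)-16-(2,5-dihydroxy-3-methylphenyl)-2,6,10,14-tetramethylhexadeca-2,6,10,14-tetraene-1,12-diol (target)
Conditions: Bu4NF (4 equiv), AcOH (4 equiv), degassed THF, 0 °C to rt, argon
Reagents that add atoms: none
Why: fluoride cleaves the two aryl silyl ethers and the allylic silyl ether in one operation under nearly neutral conditions, so the ionisable C12 allylic alcohol, the olefin geometries and the stereocentre stay untouched, and exclusion of air keeps the hydroquinone from oxidising.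

Compound list
1 | (4-bromobut-1-yn-1-yl)trimethylsilane | C[Si](C)(C)C#CCCBr | starting material
2 | methacrolein (2-methylprop-2-enal) | C=C(C)C=O | starting material
3 | [4-(trimethylsilyl)but-3-yn-1-yl]magnesium bromide | C[Si](C)(C)C#CCC[Mg]Br | intermediate
4 | rac-2-methyl-7-(trimethylsilyl)hept-1-en-6-yn-3-ol | C=C(C)C(O)CCC#C[Si](C)(C)C | intermediate
5 | mixed ketene acetal (1-ethoxyvinyl ether of 4) | C=C(OCC)OC(CCC#C[Si](C)(C)C)C(C)=C | intermediate
6 | ethyl (E)-4-methyl-9-(trimethylsilyl)non-4-en-8-ynoate | CCOC(=O)CC/C(C)=C/CCC#C[Si](C)(C)C | intermediate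
7 | (E)-4-methyl-9-(trimethylsilyl)non-4-en-8-ynal | O=CCC/C(C)=C/CCC#C[Si](C)(C)C | intermediate
8 | lithium β-oxido ylide from 7 and ethylidenetriphenylphosphorane | [Li+].[O-]C(CC/C(C)=C/CCC#C[Si](C)(C)C)C(C)=P(c1ccccc1)(c1ccccc1)c1ccccc1 | intermediate
9 | (2Z,6E)-2,6-dimethyl-11-(trimethylsilyl)undeca-2,6-dien-10-yn-1-ol | C/C(=C/CC/C(C)=C/CCC#C[Si](C)(C)C)CO | intermediate
10 | tert-butyl{[(2Z,6E)-2,6-dimethyl-11-(trimethylsilyl)undeca-2,6-dien-10-yn-1-yl]oxy}dimethylsilane | C/C(=C/CC/C(C)=C/CCC#C[Si](C)(C)C)CO[Si](C)(C)C(C)(C)C | intermediate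
11 | tert-butyl{[(2Z,6E)-2,6-dimethylundeca-2,6-dien-10-yn-1-yl]oxy}dimethylsilane | C/C(=C/CC/C(C)=C/CCC#C)CO[Si](C)(C)C(C)(C)C | intermediate
12 | [(1E,5E,9Z)-11-(tert-butyldimethylsilyloxy)-2,6,10-trimethylundeca-1,5,9-trien-1-yl]dimethylalane | C/C(=C/CC/C(C)=C/CC/C(C)=C/[Al](C)C)CO[Si](C)(C)C(C)(C)C | intermediate
13 | 2-[(1E,5E,9Z)-11-(tert-butyldimethylsilyloxy)-2,6,10-trimethylundeca-1,5,9-trien-1-yl]-4,4,5,5-tetramethyl-1,3,2-dioxaborolane | C/C(=C/CC/C(C)=C/CC/C(C)=C/B1OC(C)(C)C(C)(C)O1)CO[Si](C)(C)C(C)(C)C | intermediate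
14 | 2,6-dimethylbenzene-1,4-diol | Cc1cc(O)cc(C)c1O | starting material
15 | 2,5-bis(tert-butyldimethylsilyloxy)-1,3-dimethylbenzene | Cc1cc(O[Si](C)(C)C(C)(C)C)cc(C)c1O[Si](C)(C)C(C)(C)C | intermediate
16 | 1-(bromomethyl)-2,5-bis(tert-butyldimethylsilyloxy)-3-methylbenzene | BrCc1cc(O[Si](C)(C)C(C)(C)C)cc(C)c1O[Si](C)(C)C(C)(C)C | intermediate
17 | prop-1-yn-1-ylmagnesium bromide | CC#C[Mg]Br | starting material
18 | 1-(but-2-yn-1-yl)-2,5-bis(tert-butyldimethylsilyloxy)-3-methylbenzene | CC#CCc1cc(O[Si](C)(C)C(C)(C)C)cc(C)c1O[Si](C)(C)C(C)(C)C | intermediate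
19 | {(E)-4-[2,5-bis(tert-butyldimethylsilyloxy)-3-methylphenyl]but-2-en-2-yl}chloridobis(cyclopentadienyl)zirconium | Cl[Zr](C1C=CC=C1)(C1C=CC=C1)/C(C)=C/Cc1cc(O[Si](C)(C)C(C)(C)C)cc(C)c1O[Si](C)(C)C(C)(C)C | intermediate
20 | 1-[(E)-3-bromobut-2-en-1-yl]-2,5-bis(tert-butyldimethylsilyloxy)-3-methylbenzene | Br/C(C)=C/Cc1cc(O[Si](C)(C)C(C)(C)C)cc(C)c1O[Si](C)(C)C(C)(C)C | intermediate
21 | tetravinylstannane | C=C[Sn](C=C)(C=C)C=C | starting material
22 | vinyllithium | [Li]C=C | intermediate
23 | lithium [(1E,5E,9Z)-11-(tert-butyldimethylsilyloxy)-2,6,10-trimethylundeca-1,5,9-trien-1-yl](vinyl)(pinacolato)borate | C/C(=C/CC/C(C)=C/CC/C(C)=C/[B-]1(C=C)OC(C)(C)C(C)(C)O1)CO[Si](C)(C)C(C)(C)C.[Li+] | intermediate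
24 | 2-{(2Z,6E,10E,12R,14E)-16-[2,5-bis(tert-butyldimethylsilyloxy)-3-methylphenyl]-1-(tert-butyldimethylsilyloxy)-2,6,10,14-tetramethylhexadeca-2,6,10,14-tetraen-12-yl}-4,4,5,5-tetramethyl-1,3,2-dioxaborolane | C/C(=C/CC/C(C)=C/CC/C(C)=C/[C@H](B1OC(C)(C)C(C)(C)O1)C/C(C)=C/Cc1cc(O[Si](C)(C)C(C)(C)C)cc(C)c1O[Si](C)(C)C(C)(C)C)CO[Si](C)(C)C(C)(C)C | intermediate
25 | (2Z,6E,10E,12R,14E)-16-[2,5-bis(tert-butyldimethylsilyloxy)-3-methylphenyl]-1-(tert-butyldimethylsilyloxy)-2,6,10,14-tetramethylhexadeca-2,6,10,14-tetraen-12-ol | C/C(=C/CC/C(C)=C/CC/C(C)=C/[C@H](O)C/C(C)=C/Cc1cc(O[Si](C)(C)C(C)(C)C)cc(C)c1O[Si](C)(C)C(C)(C)C)CO[Si](C)(C)C(C)(C)C | intermediate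
26 | (2Z,6E,10E,12R,14E)-16-(2,5-dihydroxy-3-methylphenyl)-2,6,10,14-tetramethylhexadeca-2,6,10,14-tetraene-1,12-diol | C/C(=C/CC/C(C)=C/CC/C(C)=C/[C@H](O)C/C(C)=C/Cc1cc(O)cc(C)c1O)CO | target

Total step count: 13. Longest linear sequence: 9 steps (steps 1 to 7, 12, 13).

Steps most likely to fail

1. Step 12.
- **Risk:** halide inhibition of the cationic palladium pathway, direct Suzuki-type alkenyl transfer in place of the metallate shift, β-hydride elimination before reductive elimination, or weak facial selectivity with the hindered 1-methylalkenylpalladium species.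
- **Fallback (lithiation–borylation):** this forms the same C11–C12 bond by a reagent-controlled 1,2-shift. It sets out from 16 and 13 and comes back at 24.
- But-3-yn-1-ol is methylaluminated (Me3Al, Cp2ZrCl2) to the alkenylalane F1. This is cross-coupled in the same flask with 16 under Pd(PPh3)4 (Negishi alkenyl–benzyl coupling) to the (E)-homoallylic alcohol F2.
- N,N-Diisopropylcarbamoyl chloride and Et3N turn it into the carbamate F3.
- s-BuLi/(−)-sparteine in Et2O at −78 °C removes the pro-S hydrogen next to oxygen to give the (S)-α-lithio carbamate F4, which 13 borylates with retention to the boronate complex F5.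
- MgBr2·OEt2 and warming trigger the stereoinvertive 1,2-shift of the C11 alkenyl group with loss of the carbamate. This gives 24, which is oxidised as in step 12.

2. Step 9.
- **Risk:** electrophilic bromination of the electron-rich ring in competition with the radical chain, and bromination of both methyl groups.
- **Fallback (electron-poor ring for the radical step, protecting groups exchanged afterwards):** it sets out from 14 and comes back at 18.
- Ac2O/pyridine gives the diacetate F6. NBS/AIBN brominates one methyl group of this deactivated ring to the bromomethyl diacetate F7.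
- A Stille coupling with tributyl(prop-1-yn-1-yl)stannane (Pd2(dba)3, AsPh3), which tolerates the esters, gives the butynyl diacetate F8.
- i-Bu2AlH at −78 °C cleaves both acetates without base to the butynylhydroquinone F9. TBSCl/imidazole then gives 18.

3. Step 4.
- **Risk:** enolisation of the aldehyde, incomplete capture of the β-oxido ylide by slowly depolymerising paraformaldehyde, and erosion of the olefin geometry.
- **Fallback (Still–Gennari olefination, then reduction):** it sets out from 7 and comes back at 9.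
- Ethyl 2-[bis(2,2,2-trifluoroethoxy)phosphoryl]propanoate, KN(SiMe3)2 and 18-crown-6 in THF at −78 °C give the (Z)-enoate F10 under kinetic control. i-Bu2AlH (2.2 equiv) reduces it to 9.

Further compounds
F1 | step 12 | [(E)-4-(dimethylalumanyloxy)-2-methylbut-1-en-1-yl]dimethylalane | C[Al](C)/C=C(\C)CCO[Al](C)C
F2 | step 12 | (E)-5-[2,5-bis(tert-butyldimethylsilyloxy)-3-methylphenyl]-3-methylpent-3-en-1-ol | OCC/C(C)=C/Cc1cc(O[Si](C)(C)C(C)(C)C)cc(C)c1O[Si](C)(C)C(C)(C)C
F3 | step 12 | (E)-5-[2,5-bis(tert-butyldimethylsilyloxy)-3-methylphenyl]-3-methylpent-3-en-1-yl N,N-diisopropylcarbamate | CC(C)N(C(C)C)C(=O)OCC/C(C)=C/Cc1cc(O[Si](C)(C)C(C)(C)C)cc(C)c1O[Si](C)(C)C(C)(C)C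
F4 | step 12 | (S,E)-5-[2,5-bis(tert-butyldimethylsilyloxy)-3-methylphenyl]-1-lithio-3-methylpent-3-en-1-yl N,N-diisopropylcarbamate | CC(C)N(C(C)C)C(=O)O[C@@H]([Li])C/C(C)=C/Cc1cc(O[Si](C)(C)C(C)(C)C)cc(C)c1O[Si](C)(C)C(C)(C)C
F5 | step 12 | lithium boronate complex of F4 and 13 | C/C(=C/CC/C(C)=C/CC/C(C)=C/[B-]1(OC(C)(C)C(C)(C)O1)[C@H](OC(=O)N(C(C)C)C(C)C)C/C(C)=C/Cc1cc(O[Si](C)(C)C(C)(C)C)cc(C)c1O[Si](C)(C)C(C)(C)C)CO[Si](C)(C)C(C)(C)C.[Li+]
F6 | step 9 | 2,6-dimethyl-1,4-phenylene diacetate | CC(=O)Oc1cc(C)c(OC(C)=O)c(C)c1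
F7 | step 9 | 2-(bromomethyl)-6-methyl-1,4-phenylene diacetate | CC(=O)Oc1cc(C)c(OC(C)=O)c(CBr)c1
F8 | step 9 | 2-(but-2-yn-1-yl)-6-methyl-1,4-phenylene diacetate | CC#CCc1cc(OC(C)=O)cc(C)c1OC(C)=O
F9 | step 9 | 2-(but-2-yn-1-yl)-6-methylbenzene-1,4-diol | CC#CCc1cc(O)cc(C)c1O
F10 | step 4 | ethyl (2Z,6E)-2,6-dimethyl-11-(trimethylsilyl)undeca-2,6-dien-10-ynoate | CCOC(=O)/C(C)=C\CC/C(C)=C/CCC#C[Si](C)(C)C
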